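5 questions stand on 4 flasks, and you can work them by following one molecule of substrate to the fork it reaches as intermediate.

| flask | substrate | second nucleophile | solid first nucleophile | protic impurity | remark | time |
|---|---|---|---|---|---|---|
| north-east | 28 mM | 84 mM | 28 mM | 28 mM | run made earlier |  |
| south | 28 mM | 84 mM | 39 mM | 28 mM | run made earlier |  |
| north-west | 28 mM | 84 mM | 62 mM | 28 mM | run made earlier |  |
| north | 28 mM | 170 mM | 28 mM | 28 mM | run made earlier |  |
| Sunday's | 28 mM | 84.0 mM (fed, over 1.5 h) | 28.0 mM | 28.0 mM | all else is in the flask from the start; the feed brings no volume worth counting | 8.0 h |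
| Tuesday's | 28 mM (fed, over 1.5 h) | 84.0 mM | 28.0 mM | 28.0 mM | all else is in the flask from the start; the feed brings no volume worth counting | 8.0 h |
| Friday's | 28 mM (fed, over 25 min) | 84.0 mM | 28.0 mM | 28.0 mM | all else is in the flask from the start; the feed brings no volume worth counting | 8.0 h |
| Wednesday's | 28 mM | 84.0 mM | 28.0 mM | 28.0 mM | everything together at the start | 8.0 h |

| run | time / h | other capture product / % | target / % |
|---|---|---|---|
| north-east | 0.667 | 85.0 | 5.3 |
| north-east | 1.00 | 88.8 | 7.9 |
| north-east | 2.00 | 92.3 | 9.1 |
| north-east | 3.00 | 90.8 | 8.7 |
| north-east | 5.00 | 93.0 | 9.5 |
| north-east | 8.00 | 93.6 | 8.1 |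
| south | 0.500 | 77.4 | 3.3 |
| south | 1.50 | 89.7 | 8.0 |
| south | 3.00 | 91.6 | 8.1 |
| south | 4.00 | 89.9 | 7.4 |
| south | 6.00 | 90.0 | 8.3 |
| south | 8.00 | 90.2 | 8.2 |
| north-west | 0.667 | 84.5 | 5.5 |
| north-west | 1.00 | 89.3 | 6.2 |
| north-west | 2.00 | 91.5 | 11.1 |
| north-west | 3.00 | 90.9 | 8.2 |
| north-west | 5.00 | 91.7 | 8.3 |
| north-west | 8.00 | 89.4 | 7.9 |
| north | 1.50 | 95.0 | 4.6 |
| north | 3.00 | 95.1 | 5.2 |
| north | 5.00 | 95.2 | 5.3 |
| north | 6.00 | 93.8 | 4.4 |
| north | 8.00 | 95.5 | 5.4 |

(scatter of a reading: 1 percentage point)

1. the flask that comes out highest in amount of other capture product, in percent of the substrate charged, or "all alike" when all lie within 1.5 percentage points (Sunday's / Tuesday's / Friday's / Wednesday's / all alike)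
2. other capture product at the end, in percent of the substrate charged, Sunday's
3. other capture product at the end, in percent of the substrate charged, Tuesday's
4. other capture product at the end, in percent of the substrate charged, Friday's
5. other capture product at the end, in percent of the substrate charged, Wednesday's

- in percentages every species weighs as the substrate in it: one idle adduct counts as two
- for target the idle adduct is counted in
- as a solid, counted per litre of solution: solid first nucleophile
- the analysis behind the earlier runs scatters by 1 percentage point, standard deviation
- steps that have been proposed: substrate -> intermediate; first nucleophile + intermediate -> target; second nucleophile + intermediate -> other capture product; substrate + target <-> idle adduct; solid first nucleophile <-> first nucleophile; second nucleophile + protic impurity -> quenched reagent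
- at the start none of the solid first nucleophile is in solution
- in an amount of target, one idle adduct counts as one target

At the fork, intermediate goes to target with first nucleophile or to other capture product with second nucleophile, whose concentration I call D. Let c* be the break-even level, the selectivity factor written as a concentration: the D at which the molecule has even chances. It is read as D times target over other capture product, and the share of other capture product is then D/(D+c*). The last 3 readings of the north-east run give c* = 7.96 mM, and those of the north run, with twice the second nucleophile, give 9.02 mM.

Turn the question round: what must be true for a fed flask to beat Wednesday's? Wednesday's has the charges of the north-east run, so its D/c* is 10.5 and its share 91.3%, and a fed flask must offer its forks a higher ratio. In Sunday's, the feed completes the charge of second nucleophile at its end, so D stands below that charge while the feed runs. Tuesday's and Friday's move the forks later, but there the readings point to a higher c*, since the first north-east reading gives 5.24 mM and the later increments, reckoned at the charge, give about 39.0 mM. So I put Wednesday's highest and set no number on the others.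

The forecast also names Wednesday's, with 60% for Sunday's, 77% for Tuesday's, 86% for Friday's and 91% for Wednesday's, holding that “Feeding the second nucleophile keeps it scarce”.

The flasks give 87.2% for Sunday's, 77.8% for Tuesday's, 87.9% for Friday's and 91.5% for Wednesday's, so Wednesday's comes out highest.

    substrate → intermediate (k = 0.0612 min⁻¹)
    first nucleophile + intermediate → target (k = 189 M⁻¹ min⁻¹)
    second nucleophile + intermediate → other capture product (k = 20.6 M⁻¹ min⁻¹)
    substrate + target ⇌ idle adduct, settled at all times (K = 38.0 M⁻¹)
    solid first nucleophile ⇌ first nucleophile, rate k5*(cs5 - [first nucleophile]) while solid is left; crystals form when [first nucleophile] > cs5 (solubility = 18.0 mM, k = 0.00430 min⁻¹)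
    second nucleophile + protic impurity → quenched reagent (k = 0.109 M⁻¹ min⁻¹)

The forecast parts from the flask on Sunday's. At the read c*, Sunday's 87.2% corresponds to D = 54.2 mM, and Sunday's held 54.2 mM at 1.50 h. The neighbouring flask is Wednesday's with 21 mM of second nucleophile, 0.750 equiv. There the reckoning gives 72.5%, and the charge allows 75.0%. That flask gives 71.3% of other capture product and 28.7% of target, with 0.0838% of its second nucleophile left.

The earlier runs and the new flask were generated by integration on assumed constants; the scatter is artificial.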